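**Plan**

- The retrosynthesis opens ring C at O1–C2 (cyclodehydration of an ortho-hydroxyaryl 1,3-diketone) and then cuts C3–C4, with the C2–C3–C4 dicarbonyl unit carried as a 3,5-diarylisoxazole.
- Enabling feature: C4 is bonded to C4a of ring A, and both neighbours of C4a (C5 and C8a) carry oxygen. A nitrile oxide on that carbon is therefore flanked by two ortho alkoxy groups and can be isolated, and C2–C3–C4 has the 1,3-dioxygenation pattern that an isoxazole stores.
- Forward, ring A is fully oxygenated first: phloroglucinol, tris-MOM ether, dibromide, dimethoxy arene, aldehyde, oxime, nitrile oxide. The ring B alkyne comes from 2,3-dimethoxybenzaldehyde in one step.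
- The isoxazole ring then forms by [3+2] cycloaddition (C3–C4 and the O–C2 bond). Ring C closes last, after N–O cleavage, MOM removal and hydrolysis.
- The target has no stereocenter. The only stereo-elements on the way are the oxime and enaminone double bonds and one transient racemic hemiaminal carbon, and none reaches the product.

Key step: step 8

Assumption: in acidic methanol each MOM group leaves as dimethoxymethane. Ring A of the unmasked diketone has two equivalent ortho hydroxyls, so closure through either one gives the same flavone.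

**Route**

Step 1
Reactants: 1 phloroglucinol (benzene-1,3,5-triol)
Product: 2 1,3,5-tris(methoxymethoxy)benzene
Conditions: MOMCl (4.5 equiv), iPr2NEt (6 equiv), CH2Cl2/DMF, 0 °C → rt
Reagents that add atoms: chloromethyl methyl ether (MOMCl), COCCl
Why: O-alkylation of the three phenols (MOM protection) should prevail over C-alkylation because MOMCl is a hard, oxocarbenium-like electrophile and the amine base keeps the phenoxide concentration low.

Step 2
Reactants: 2 1,3,5-tris(methoxymethoxy)benzene
Product: 3 2,4-dibromo-1,3,5-tris(methoxymethoxy)benzene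
Conditions: NBS (2.05 equiv), MeCN, 0 °C → rt, dark
Reagents that add atoms: N-bromosuccinimide, O=C1CCC(=O)N1Br
Why: Electrophilic aromatic bromination of a ring whose CH positions are each activated by three alkoxy groups should stop at the dibromide by stoichiometry, since each bromine deactivates and crowds the ring, and the non-acidic medium spares the MOM acetals.

Step 3
Reactants: 3 2,4-dibromo-1,3,5-tris(methoxymethoxy)benzene
Product: 4 2,4-dimethoxy-1,3,5-tris(methoxymethoxy)benzene
Conditions: NaOMe (excess), CuBr (0.2 equiv), MeOH/DMF, 110 °C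
Reagents that add atoms: sodium methoxide, [Na+].[O-]C
Why: Ullmann-type copper-catalysed methoxylation should exchange both aryl bromides for methoxy groups, and the MOM acetals are inert to hot methoxide.

Step 4
Reactants: 4 2,4-dimethoxy-1,3,5-tris(methoxymethoxy)benzene
Product: 7 3,5-dimethoxy-2,4,6-tris(methoxymethoxy)benzaldehyde, via aryllithium 5 (not isolated), via lithium hemiaminal alkoxide 6 (not isolated)
Conditions: n-BuLi, TMEDA, THF, 0 °C; DMF, −78 °C → rt; H2O
Reagents that add atoms: N,N-dimethylformamide, CN(C)C=O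
Why: Directed ortho-metalation should occur at the only ring hydrogen, which sits between two lithium-chelating MOM ethers, and Bouveault-type formylation with DMF gives a racemic tetrahedral adduct that collapses to the aldehyde on aqueous work-up.

Step 5
Reactants: 7 3,5-dimethoxy-2,4,6-tris(methoxymethoxy)benzaldehyde
Product: 8 (E)-3,5-dimethoxy-2,4,6-tris(methoxymethoxy)benzaldehyde oxime
Conditions: NH2OH·HCl, NaOAc, EtOH/H2O, 50 °C
Reagents that add atoms: hydroxylamine hydrochloride, NO.Cl
Why: Oxime condensation of an aldehyde is reliable even with two ortho substituents, and the acetate buffer keeps the medium too weakly acidic to cleave MOM ethers.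

Step 6
Reactants: 8 (E)-3,5-dimethoxy-2,4,6-tris(methoxymethoxy)benzaldehyde oxime
Product: 10 3,5-dimethoxy-2,4,6-tris(methoxymethoxy)benzonitrile oxide, via hydroximoyl chloride 9 (not isolated)
Conditions: NCS, DMF, rt; then Et3N, 0 °C
Reagents that add atoms: none
Why: Chlorination of the aldoxime to the hydroximoyl chloride followed by dehydrochlorination (Huisgen method) should give a nitrile oxide that can be isolated, because the two ortho MOM ethers block dimerisation to the furoxan and the fully substituted ring offers NCS no site for ring chlorination.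

Step 7
Reactants: 11 2,3-dimethoxybenzaldehyde
Product: 12 1-ethynyl-2,3-dimethoxybenzene
Conditions: Ohira–Bestmann reagent, K2CO3, MeOH, rt
Reagents that add atoms: dimethyl (1-diazo-2-oxopropyl)phosphonate, COP(=O)(OC)C(=[N+]=[N-])C(C)=O
Why: Seyferth–Gilbert homologation in the Ohira–Bestmann variant converts a non-enolisable aryl aldehyde into the terminal alkyne through a diazoalkene and 1,2-hydride shift of the derived alkylidene carbene.

Step 8
Reactants: 10 3,5-dimethoxy-2,4,6-tris(methoxymethoxy)benzonitrile oxide; 12 1-ethynyl-2,3-dimethoxybenzene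
Product: 13 3-[3,5-dimethoxy-2,4,6-tris(methoxymethoxy)phenyl]-5-(2,3-dimethoxyphenyl)isoxazole
Conditions: PhMe, 85 °C (12 in 1.5-fold excess)
Reagents that add atoms: none
Why: Nitrile oxide 10 and terminal alkyne 12 should combine in a concerted, asynchronous Huisgen 1,3-dipolar cycloaddition in which the nitrile oxide carbon bonds to the terminal alkyne carbon (the future C3–C4 bond) and the oxide oxygen bonds to the aryl-bearing alkyne carbon (the future C2, fixed at the ketone oxidation level). The closest known reaction type is the addition of mesitonitrile oxide and other 2,6-disubstituted aryl nitrile oxides to arylacetylenes, which gives 3,5-diarylisoxazoles. The isoxazole ring closes in this single suprafacial six-electron event as an intermolecular (3+2) annulation, with both ring bonds made at once and the ring aromatic as formed. No stereocenter arises. The step needs 3,5- over 3,4-regioselectivity, which the terminal alkyne secures, because the crowded dipole carbon goes to the unhindered CH terminus and the frontier-orbital interaction (dipole LUMO with the larger HOMO coefficient at the terminal carbon of the arylacetylene) points the same way. It also needs the dipole to outlast a slow addition, which the two ortho MOM ethers secure by blocking furoxan formation, while the temperature stays below the range in which hindered nitrile oxides isomerise to isocyanates.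

Step 9
Reactants: 13 3-[3,5-dimethoxy-2,4,6-tris(methoxymethoxy)phenyl]-5-(2,3-dimethoxyphenyl)isoxazole
Product: 14 (Z)-3-amino-3-[3,5-dimethoxy-2,4,6-tris(methoxymethoxy)phenyl]-1-(2,3-dimethoxyphenyl)prop-2-en-1-one
Conditions: Mo(CO)6, MeCN/H2O, 80 °C
Reagents that add atoms: none
Why: Reductive N–O cleavage of an isoxazole by zerovalent molybdenum in wet acetonitrile should give the hydrogen-bonded Z vinylogous amide under neutral conditions that leave MOM ethers, aryl methyl ethers and the ketone untouched.

Step 10
Reactants: 14 (Z)-3-amino-3-[3,5-dimethoxy-2,4,6-tris(methoxymethoxy)phenyl]-1-(2,3-dimethoxyphenyl)prop-2-en-1-one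
Product: 17 5,7-dihydroxy-6,8,2',3'-tetramethoxyflavone, via trihydroxy enaminone 15 (not isolated), via trihydroxy 1,3-diketone 16 (not isolated)
Conditions: 3 M aq HCl, MeOH, 65 °C
Reagents that add atoms: water, O
Why: Acid-catalysed MOM acetal cleavage, hydrolysis of the vinylogous amide to the 1,3-diketone and cyclodehydration (the closing step of a Baker–Venkataraman flavone synthesis) should run in one pot, with the fully substituted ring A offering no site for capture of the released formaldehyde equivalent.

**Compound list**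

1 | phloroglucinol | Oc1cc(O)cc(O)c1 | starting material
2 | 1,3,5-tris(methoxymethoxy)benzene | COCOc1cc(OCOC)cc(OCOC)c1 | intermediate
3 | 2,4-dibromo-1,3,5-tris(methoxymethoxy)benzene | COCOc1cc(OCOC)c(Br)c(OCOC)c1Br | intermediate
4 | 2,4-dimethoxy-1,3,5-tris(methoxymethoxy)benzene | COCOc1cc(OCOC)c(OC)c(OCOC)c1OC | intermediate
5 | [3,5-dimethoxy-2,4,6-tris(methoxymethoxy)phenyl]lithium (not isolated) | [Li]c1c(OCOC)c(OC)c(OCOC)c(OC)c1OCOC | intermediate
6 | lithium (dimethylamino)[3,5-dimethoxy-2,4,6-tris(methoxymethoxy)phenyl]methanolate, racemic (not isolated) | [Li]OC(N(C)C)c1c(OCOC)c(OC)c(OCOC)c(OC)c1OCOC | intermediate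
7 | 3,5-dimethoxy-2,4,6-tris(methoxymethoxy)benzaldehyde | O=Cc1c(OCOC)c(OC)c(OCOC)c(OC)c1OCOC | intermediate
8 | (E)-3,5-dimethoxy-2,4,6-tris(methoxymethoxy)benzaldehyde oxime | O/N=C/c1c(OCOC)c(OC)c(OCOC)c(OC)c1OCOC | intermediate
9 | (Z)-N-hydroxy-3,5-dimethoxy-2,4,6-tris(methoxymethoxy)benzimidoyl chloride (not isolated) | O/N=C(\Cl)c1c(OCOC)c(OC)c(OCOC)c(OC)c1OCOC | intermediate
10 | 3,5-dimethoxy-2,4,6-tris(methoxymethoxy)benzonitrile oxide | [O-][N+]#Cc1c(OCOC)c(OC)c(OCOC)c(OC)c1OCOC | intermediate
11 | 2,3-dimethoxybenzaldehyde | COc1cccc(C=O)c1OC | starting material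
12 | 1-ethynyl-2,3-dimethoxybenzene | C#Cc1cccc(OC)c1OC | intermediate
13 | 3-[3,5-dimethoxy-2,4,6-tris(methoxymethoxy)phenyl]-5-(2,3-dimethoxyphenyl)isoxazole | COCOc1c(OC)c(OCOC)c(-c2cc(-c3cccc(OC)c3OC)on2)c(OCOC)c1OC | intermediate
14 | (Z)-3-amino-3-[3,5-dimethoxy-2,4,6-tris(methoxymethoxy)phenyl]-1-(2,3-dimethoxyphenyl)prop-2-en-1-one | N/C(=C\C(=O)c1cccc(OC)c1OC)c1c(OCOC)c(OC)c(OCOC)c(OC)c1OCOC | intermediate
15 | (Z)-3-amino-1-(2,3-dimethoxyphenyl)-3-(2,4,6-trihydroxy-3,5-dimethoxyphenyl)prop-2-en-1-one (not isolated) | N/C(=C\C(=O)c1cccc(OC)c1OC)c1c(O)c(OC)c(O)c(OC)c1O | intermediate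
16 | 1-(2,3-dimethoxyphenyl)-3-(2,4,6-trihydroxy-3,5-dimethoxyphenyl)propane-1,3-dione (not isolated) | COc1cccc(C(=O)CC(=O)c2c(O)c(OC)c(O)c(OC)c2O)c1OC | intermediate
17 | 5,7-dihydroxy-6,8,2',3'-tetramethoxyflavone [2-(2,3-dimethoxyphenyl)-5,7-dihydroxy-6,8-dimethoxy-4H-chromen-4-one] | COc1cccc(-c2cc(=O)c3c(O)c(OC)c(O)c(OC)c3o2)c1OC | target

**Step count**

Total step count: 10.
Longest linear sequence: 9 steps (steps 1–6 and 8–10, from phloroglucinol). The alkyne branch is one step (step 7).

**Steps most likely to fail**

1. Step 8. The addition of a doubly shielded dipole carbon to an ortho-substituted arylacetylene may be slower than thermal isomerisation of the nitrile oxide to the isocyanate or its gradual decomposition, and some 3,4-regioisomer may form. The fallback sets out from aldehyde 7 and alkyne 12 and returns at target 17, forming C3–C4 by carbonyl addition. Alkyne 12 is deprotonated (n-BuLi, THF, −78 °C) to [(2,3-dimethoxyphenyl)ethynyl]lithium F1, which should add to 7 to give the racemic propargylic alcohol 1-[3,5-dimethoxy-2,4,6-tris(methoxymethoxy)phenyl]-3-(2,3-dimethoxyphenyl)prop-2-yn-1-ol F2. Oxidation with MnO2 (CH2Cl2, rt) should give the ynone 1-[3,5-dimethoxy-2,4,6-tris(methoxymethoxy)phenyl]-3-(2,3-dimethoxyphenyl)prop-2-yn-1-one F3. HCl in MeOH removes the MOM ethers to give 3-(2,3-dimethoxyphenyl)-1-(2,4,6-trihydroxy-3,5-dimethoxyphenyl)prop-2-yn-1-one F4, and K2CO3 in acetone should close ring C by 6-endo-dig oxa-Michael addition to give 17.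

2. Step 3. Each bromide is wedged between two MOM ethers, so copper-mediated hydrodebromination may outrun methoxylation, or the exchange may stop after one bromide. The fallback sets out from 2 and returns at 4, installing each oxygen by directed metalation. Lithiation of 2 (n-BuLi, THF, 0 °C) gives [2,4,6-tris(methoxymethoxy)phenyl]lithium F5, B(OMe)3 traps it as dimethyl [2,4,6-tris(methoxymethoxy)phenyl]boronate F6, and H2O2/aq NaOH oxidises this to 2,4,6-tris(methoxymethoxy)phenol F7. MeI/K2CO3 in acetone gives 2-methoxy-1,3,5-tris(methoxymethoxy)benzene F8. The same sequence is repeated at one of the two equivalent remaining positions, through [3-methoxy-2,4,6-tris(methoxymethoxy)phenyl]lithium F9, dimethyl [3-methoxy-2,4,6-tris(methoxymethoxy)phenyl]boronate F10 and 3-methoxy-2,4,6-tris(methoxymethoxy)phenol F11. Methylation of F11 with MeI/K2CO3 gives 4.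

3. Step 9. Complexation of Mo(CO)6 at the ring nitrogen, which is shielded by the two ortho MOM ethers, may be slow, leaving N–O cleavage incomplete, and prolonged heating in wet acetonitrile may erode MOM ethers to mixtures. The fallback sets out from 13 and returns at 15, reversing the order of deprotection and reduction. HCl in MeOH at 50 °C should remove the MOM ethers from the acid-stable isoxazole to give 3-(2,4,6-trihydroxy-3,5-dimethoxyphenyl)-5-(2,3-dimethoxyphenyl)isoxazole F12, whose ortho substituents are now only hydroxyls. Catalytic hydrogenolysis (H2, Pd/C, EtOH, rt) should then cleave the N–O bond to give 15, which is carried through the hydrolysis and cyclodehydration of step 10 (3 M aq HCl, MeOH, 65 °C) to 17.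

**Further compounds**

F1 | step 8 | [(2,3-dimethoxyphenyl)ethynyl]lithium | [Li]C#Cc1cccc(OC)c1OC
F2 | step 8 | racemic 1-[3,5-dimethoxy-2,4,6-tris(methoxymethoxy)phenyl]-3-(2,3-dimethoxyphenyl)prop-2-yn-1-ol | COCOc1c(OC)c(OCOC)c(C(O)C#Cc2cccc(OC)c2OC)c(OCOC)c1OC
F3 | step 8 | 1-[3,5-dimethoxy-2,4,6-tris(methoxymethoxy)phenyl]-3-(2,3-dimethoxyphenyl)prop-2-yn-1-one | COCOc1c(OC)c(OCOC)c(C(=O)C#Cc2cccc(OC)c2OC)c(OCOC)c1OC
F4 | step 8 | 3-(2,3-dimethoxyphenyl)-1-(2,4,6-trihydroxy-3,5-dimethoxyphenyl)prop-2-yn-1-one | COc1cccc(C#CC(=O)c2c(O)c(OC)c(O)c(OC)c2O)c1OC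
F5 | step 3 | [2,4,6-tris(methoxymethoxy)phenyl]lithium | [Li]c1c(OCOC)cc(OCOC)cc1OCOC
F6 | step 3 | dimethyl [2,4,6-tris(methoxymethoxy)phenyl]boronate | COCOc1cc(OCOC)c(B(OC)OC)c(OCOC)c1
F7 | step 3 | 2,4,6-tris(methoxymethoxy)phenol | COCOc1cc(OCOC)c(O)c(OCOC)c1
F8 | step 3 | 2-methoxy-1,3,5-tris(methoxymethoxy)benzene | COCOc1cc(OCOC)c(OC)c(OCOC)c1
F9 | step 3 | [3-methoxy-2,4,6-tris(methoxymethoxy)phenyl]lithium | [Li]c1c(OCOC)c(OC)c(OCOC)cc1OCOC
F10 | step 3 | dimethyl [3-methoxy-2,4,6-tris(methoxymethoxy)phenyl]boronate | COB(OC)c1c(OCOC)c(OC)c(OCOC)cc1OCOC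
F11 | step 3 | 3-methoxy-2,4,6-tris(methoxymethoxy)phenol | Oc1c(OCOC)c(OC)c(OCOC)cc1OCOC
F12 | step 9 | 3-(2,4,6-trihydroxy-3,5-dimethoxyphenyl)-5-(2,3-dimethoxyphenyl)isoxazole | COc1cccc(-c2cc(-c3c(O)c(OC)c(O)c(OC)c3O)no2)c1OC
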